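**Plan**

- Numbering: oxolane ring A is O1, C2 (3,4,5-trimethoxyphenyl), C3 (CH2OH), C4 (3,4-dimethoxybenzyl), C5; the target is the all-cis (2R,3R,4R) isomer.
- Retrosynthesis: taking CH2OH back to CO2Me and C2–H/C3–H back to C2=C3 uncovers in ring A the array O1–C2=C3–C(=O)OMe, a cyclic β-alkoxy acrylate beside C4. This array is cut at O1–C2 and at C3–CO2Me in one operation (alkynol + CO + MeOH).
- The open-chain alkynol is cut at aryl–C2 (Sonogashira), at C2≡C3 back to an aldehyde (one-carbon homologation) and at C4–C5 (hydroxymethylation of an acyl oxazolidinone enolate).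
- Forward: the C3–C4(CH2Ar)–C5 chain is built on the auxiliary, the alkyne and then the aryl group are added, ring A (the only ring formed) is closed together with the ester carbon, and two reductions finish.
- Stereochemistry: C4 comes from the (R)-4-benzyloxazolidin-2-one-directed hydroxymethylation; C2 and C3 are set together by cis-addition of H2 to C2=C3 on the face away from the C4 benzyl group.

Key step: step 9

Remark: from step 10 onward acids are excluded, because the electron-rich benzylic C2–O bond can ionise and the cation can alkylate the dimethoxyphenyl ring.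

**Route**

Step 1
Reactants: 1 3-(3,4-dimethoxyphenyl)propanoic acid; 2 (R)-4-benzyloxazolidin-2-one
Product: 4 (R)-4-benzyl-3-[3-(3,4-dimethoxyphenyl)propanoyl]oxazolidin-2-one, via mixed pivalic anhydride 3 (not isolated)
Conditions: PivCl, Et3N, THF, −20 °C; then 2, LiCl, −20 °C → rt
Reagents that add atoms: none
Why: N-acylation of an oxazolidinone through a pivaloyl mixed anhydride (LiCl/Et3N procedure), in which the lithium-coordinated carbamate nitrogen attacks the unhindered carbonyl of 3; no stereocentre is created.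

Step 2
Reactants: 4 (R)-4-benzyl-3-[3-(3,4-dimethoxyphenyl)propanoyl]oxazolidin-2-one
Product: 6 (R)-4-benzyl-3-[(S)-3-(3,4-dimethoxyphenyl)-2-(hydroxymethyl)propanoyl]oxazolidin-2-one, via trichlorotitanium Z-enolate 5 (not isolated)
Conditions: TiCl4, iPr2NEt, CH2Cl2, 0 °C; then 1,3,5-trioxane, TiCl4, 0 °C
Reagents that add atoms: 1,3,5-trioxane, C1OCOCO1
Why: Evans titanium-enolate hydroxymethylation (aldol-type addition to TiCl4-activated formaldehyde), in which the chelated Z-enolate 5 reacts on the face remote from the benzyl group of the (R)-auxiliary, so the new centre (the future C4) should be S in 6; it is named R in 13 only because the CIP priorities change.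

Step 3
Reactants: 6 (R)-4-benzyl-3-[(S)-3-(3,4-dimethoxyphenyl)-2-(hydroxymethyl)propanoyl]oxazolidin-2-one
Product: 7 (R)-4-benzyl-3-[(S)-3-[(tert-butyldiphenylsilyl)oxy]-2-(3,4-dimethoxybenzyl)propanoyl]oxazolidin-2-one
Conditions: TBDPSCl, imidazole, DMF, rt
Reagents that add atoms: tert-butylchlorodiphenylsilane, CC(C)(C)[Si](Cl)(c1ccccc1)c1ccccc1
Why: Imidazole-promoted silylation of a primary alcohol; the bulky, base-stable TBDPS ether keeps the two hydroxymethyl arms distinct after the auxiliary is removed and should not migrate under the later carbonate conditions.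

Step 4
Reactants: 7 (R)-4-benzyl-3-[(S)-3-[(tert-butyldiphenylsilyl)oxy]-2-(3,4-dimethoxybenzyl)propanoyl]oxazolidin-2-one
Product: 8 (R)-3-[(tert-butyldiphenylsilyl)oxy]-2-(3,4-dimethoxybenzyl)propan-1-ol
Conditions: LiBH4, H2O (1 equiv), Et2O, 0 °C
Reagents that add atoms: none
Why: Reductive cleavage of an N-acyl oxazolidinone by LiBH4 (hydride attack at the exocyclic carbonyl) should release the primary alcohol without touching the α-stereocentre and return auxiliary 2.

Step 5
Reactants: 8 (R)-3-[(tert-butyldiphenylsilyl)oxy]-2-(3,4-dimethoxybenzyl)propan-1-ol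
Product: 9 (S)-3-[(tert-butyldiphenylsilyl)oxy]-2-(3,4-dimethoxybenzyl)propanal
Conditions: Dess–Martin periodinane, pyridine, CH2Cl2, 0 °C → rt
Reagents that add atoms: none
Why: Dess–Martin oxidation of a primary alcohol under buffered, non-enolising conditions should give the α-branched aldehyde with its configuration intact; the crude aldehyde is used at once.

Step 6
Reactants: 9 (S)-3-[(tert-butyldiphenylsilyl)oxy]-2-(3,4-dimethoxybenzyl)propanal
Product: 10 (R)-tert-butyl{[2-(3,4-dimethoxybenzyl)but-3-yn-1-yl]oxy}diphenylsilane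
Conditions: dimethyl (1-diazo-2-oxopropyl)phosphonate, K2CO3, MeOH, 0 °C → rt
Reagents that add atoms: dimethyl (1-diazo-2-oxopropyl)phosphonate (Bestmann–Ohira reagent), CC(=O)C(=[N+]=[N-])P(=O)(OC)OC
Why: Ohira–Bestmann (Seyferth–Gilbert) homologation, in which the diazomethylphosphonate anion formed by methanolysis adds to the aldehyde and the derived alkylidene carbene rearranges to the terminal alkyne; α-branched β-silyloxy aldehydes are standard substrates at 0 °C.

Step 7
Reactants: 10 (R)-tert-butyl{[2-(3,4-dimethoxybenzyl)but-3-yn-1-yl]oxy}diphenylsilane; 11 5-iodo-1,2,3-trimethoxybenzene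
Product: 12 (R)-tert-butyl{[2-(3,4-dimethoxybenzyl)-4-(3,4,5-trimethoxyphenyl)but-3-yn-1-yl]oxy}diphenylsilane
Conditions: PdCl2(PPh3)2 (3 mol %), CuI (5 mol %), Et3N, THF, rt
Reagents that add atoms: none
Why: Sonogashira coupling of a terminal alkyne with an aryl iodide; the silyl ether keeps the hydroxyl from adding to the alkyne under palladium–copper catalysis.

Step 8
Reactants: 12 (R)-tert-butyl{[2-(3,4-dimethoxybenzyl)-4-(3,4,5-trimethoxyphenyl)but-3-yn-1-yl]oxy}diphenylsilane
Product: 13 (R)-2-(3,4-dimethoxybenzyl)-4-(3,4,5-trimethoxyphenyl)but-3-yn-1-ol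
Conditions: TBAF, THF, 0 °C → rt
Reagents that add atoms: none
Why: Fluoride-induced cleavage of a primary TBDPS ether; the aryl alkyne and the non-acidic propargylic C–H at the stereocentre should be inert to TBAF at room temperature.

Step 9
Reactants: 13 (R)-2-(3,4-dimethoxybenzyl)-4-(3,4,5-trimethoxyphenyl)but-3-yn-1-ol
Product: 14 methyl (R)-4-(3,4-dimethoxybenzyl)-2-(3,4,5-trimethoxyphenyl)-4,5-dihydrofuran-3-carboxylate
Conditions: PdI2 (2 mol %), KI (20 mol %), CO/air 4:1 (40 atm), MeOH, 80 °C
Reagents that add atoms: carbon monoxide, [C-]#[O+]; methanol, CO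
Why: The iodide-ligated divalent palladium formed from PdI2 and KI coordinates the alkyne, and the C5 hydroxyl adds anti at the aryl-bearing carbon, the position best able to carry positive charge next to the electron-rich trimethoxyphenyl ring, so that O1–C2 forms and a vinylpalladium sits at C3. CO inserts into the C3–Pd bond and methanol cleaves the acylpalladium to the methyl ester, releasing HI and zerovalent palladium, which O2 and HI return to PdI2 with water as the only by-product. The closest known reaction type is the PdI2/KI oxidative heterocyclisation–alkoxycarbonylation of 3-yne-1,2-diols, 2-alkynylphenols and related alkynols. The one ring formed, dihydrofuran ring A, closes in the 5-endo-dig mode, the alternative 4-exo attack at C3 leading only to a strained oxetane. No stereocentre is created, and C4 should pass through unchanged because the medium holds no base and palladium never bonds to C4. The step needs oxypalladation to outrun alkyne insertion into a methoxycarbonylpalladium species and protonolysis of the vinylpalladium; the internal aryl-polarised alkyne, the iodide-rich medium and the high CO pressure should secure this.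

Step 10
Reactants: 14 methyl (R)-4-(3,4-dimethoxybenzyl)-2-(3,4,5-trimethoxyphenyl)-4,5-dihydrofuran-3-carboxylate
Product: 15 methyl (2R,3S,4R)-4-(3,4-dimethoxybenzyl)-2-(3,4,5-trimethoxyphenyl)tetrahydrofuran-3-carboxylate
Conditions: H2 (5 atm), 5% Rh/Al2O3, EtOAc, rt
Reagents that add atoms: none
Why: Heterogeneous catalytic hydrogenation (syn addition of H2 at the metal surface) should deliver both hydrogens to the face of C2=C3 opposite the C4 benzyl group, setting C2 and C3 together and all-cis to C4; rhodium on neutral alumina is chosen over palladium to spare the benzylic C2–O bond.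

Step 11
Reactants: 15 methyl (2R,3S,4R)-4-(3,4-dimethoxybenzyl)-2-(3,4,5-trimethoxyphenyl)tetrahydrofuran-3-carboxylate
Product: 16 [(2R,3R,4R)-4-(3,4-dimethoxybenzyl)-2-(3,4,5-trimethoxyphenyl)tetrahydrofuran-3-yl]methanol
Conditions: LiAlH4, THF, 0 °C; Na2SO4·10H2O quench
Reagents that add atoms: none
Why: LiAlH4 reduction of an ester to the primary alcohol is fast at 0 °C relative to enolisation, so C3 should keep its configuration (its descriptor changes from S to R only through the priority change), and the non-acidic quench protects the 2-aryl oxolane.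

**Compound list**

1 | 3-(3,4-dimethoxyphenyl)propanoic acid | COc1ccc(CCC(=O)O)cc1OC | starting material
2 | (R)-4-benzyloxazolidin-2-one | O=C1N[C@H](Cc2ccccc2)CO1 | starting material
3 | 3-(3,4-dimethoxyphenyl)propanoic pivalic anhydride | COc1ccc(CCC(=O)OC(=O)C(C)(C)C)cc1OC | intermediate
4 | (R)-4-benzyl-3-[3-(3,4-dimethoxyphenyl)propanoyl]oxazolidin-2-one | COc1ccc(CCC(=O)N2[C@H](Cc3ccccc3)COC2=O)cc1OC | intermediate
5 | trichlorotitanium (Z)-enolate of 4 | COc1ccc(C/C=C(\O[Ti](Cl)(Cl)Cl)N2[C@H](Cc3ccccc3)COC2=O)cc1OC | intermediate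
6 | (R)-4-benzyl-3-[(S)-3-(3,4-dimethoxyphenyl)-2-(hydroxymethyl)propanoyl]oxazolidin-2-one | OC[C@H](Cc1ccc(OC)c(OC)c1)C(=O)N1[C@H](Cc2ccccc2)COC1=O | intermediate
7 | (R)-4-benzyl-3-[(S)-3-[(tert-butyldiphenylsilyl)oxy]-2-(3,4-dimethoxybenzyl)propanoyl]oxazolidin-2-one | CC(C)(C)[Si](OC[C@H](Cc1ccc(OC)c(OC)c1)C(=O)N1[C@H](Cc2ccccc2)COC1=O)(c1ccccc1)c1ccccc1 | intermediate
8 | (R)-3-[(tert-butyldiphenylsilyl)oxy]-2-(3,4-dimethoxybenzyl)propan-1-ol | CC(C)(C)[Si](OC[C@H](Cc1ccc(OC)c(OC)c1)CO)(c1ccccc1)c1ccccc1 | intermediate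
9 | (S)-3-[(tert-butyldiphenylsilyl)oxy]-2-(3,4-dimethoxybenzyl)propanal | CC(C)(C)[Si](OC[C@H](Cc1ccc(OC)c(OC)c1)C=O)(c1ccccc1)c1ccccc1 | intermediate
10 | (R)-tert-butyl{[2-(3,4-dimethoxybenzyl)but-3-yn-1-yl]oxy}diphenylsilane | CC(C)(C)[Si](OC[C@H](Cc1ccc(OC)c(OC)c1)C#C)(c1ccccc1)c1ccccc1 | intermediate
11 | 5-iodo-1,2,3-trimethoxybenzene | COc1cc(I)cc(OC)c1OC | starting material
12 | (R)-tert-butyl{[2-(3,4-dimethoxybenzyl)-4-(3,4,5-trimethoxyphenyl)but-3-yn-1-yl]oxy}diphenylsilane | CC(C)(C)[Si](OC[C@H](Cc1ccc(OC)c(OC)c1)C#Cc1cc(OC)c(OC)c(OC)c1)(c1ccccc1)c1ccccc1 | intermediate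
13 | (R)-2-(3,4-dimethoxybenzyl)-4-(3,4,5-trimethoxyphenyl)but-3-yn-1-ol | OC[C@H](Cc1ccc(OC)c(OC)c1)C#Cc1cc(OC)c(OC)c(OC)c1 | intermediate
14 | methyl (R)-4-(3,4-dimethoxybenzyl)-2-(3,4,5-trimethoxyphenyl)-4,5-dihydrofuran-3-carboxylate | COC(=O)C1=C(c2cc(OC)c(OC)c(OC)c2)OC[C@@H]1Cc1ccc(OC)c(OC)c1 | intermediate
15 | methyl (2R,3S,4R)-4-(3,4-dimethoxybenzyl)-2-(3,4,5-trimethoxyphenyl)tetrahydrofuran-3-carboxylate | COc1ccc(C[C@H]2CO[C@@H](c3cc(OC)c(OC)c(OC)c3)[C@H]2C(=O)OC)cc1OC | intermediate
16 | [(2R,3R,4R)-4-(3,4-dimethoxybenzyl)-2-(3,4,5-trimethoxyphenyl)tetrahydrofuran-3-yl]methanol | COc1ccc(C[C@H]2CO[C@@H](c3cc(OC)c(OC)c(OC)c3)[C@H]2CO)cc1OC | target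

**Step count**

Total: 11 steps. Longest linear sequence: 11 steps (1 → 16); 2 and 11 enter in single steps.

**Steps most likely to fail**

1. Step 9 (alkoxycarbonylative ring closure). The alkyne may insert into a methoxycarbonylpalladium species before the hydroxyl attacks, giving maleate-type diesters or an α-alkylidene lactone. The vinylpalladium may also be protonated by HI before CO insertion, or the HI may hydrate the alkyne. Fallback: the same two bonds are made in two known operations. Setting out from 13, iodocyclisation (I2, NaHCO3, MeCN, 0 °C; 5-endo-dig) should give (S)-3-(3,4-dimethoxybenzyl)-4-iodo-5-(3,4,5-trimethoxyphenyl)-2,3-dihydrofuran F1. Palladium-catalysed methoxycarbonylation of this vinyl iodide (PdCl2(PPh3)2, CO 1 atm, Et3N, MeOH, 60 °C) then comes back to the route at 14.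

2. Step 10 (hydrogenation of the tetrasubstituted donor–acceptor alkene). Hydrogen uptake may be slow or absent, the benzylic C2–O bond of the product may be hydrogenolysed, the methoxyarenes may be saturated on rhodium, or the facial selectivity may be incomplete. Fallback: the order of the two reductions and the catalyst class are changed. Setting out from 14, DIBAL-H (CH2Cl2, −78 °C) should give the acid-sensitive allylic alcohol [(R)-4-(3,4-dimethoxybenzyl)-2-(3,4,5-trimethoxyphenyl)-4,5-dihydrofuran-3-yl]methanol F2. Its hydroxyl-directed homogeneous hydrogenation with [Ir(cod)(PCy3)(py)]PF6 under H2 in CH2Cl2 should again add from the face opposite the C4 benzyl group and comes back to the route at the target 16, bypassing 15 and step 11.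

3. Step 2 (hydroxymethylation). TiCl4-activated formaldehyde may attack the electron-rich dimethoxyphenyl ring, and the primary aldol product may react further with excess formaldehyde to hemiformals and formals. Fallback: setting out from 4, the same titanium enolate is alkylated with benzyl chloromethyl ether (TiCl4, iPr2NEt, CH2Cl2, 0 °C), a monofunctional electrophile that delivers the oxygen already protected. This should give (R)-4-benzyl-3-[(S)-3-(benzyloxy)-2-(3,4-dimethoxybenzyl)propanoyl]oxazolidin-2-one F3 with the same facial sense. Hydrogenolysis (H2, Pd/C, EtOAc) then frees the primary alcohol and comes back to the route at 6.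

**Further compounds**

F1 | step 9 | (S)-3-(3,4-dimethoxybenzyl)-4-iodo-5-(3,4,5-trimethoxyphenyl)-2,3-dihydrofuran | IC1=C(c2cc(OC)c(OC)c(OC)c2)OC[C@@H]1Cc1ccc(OC)c(OC)c1
F2 | step 10 | [(R)-4-(3,4-dimethoxybenzyl)-2-(3,4,5-trimethoxyphenyl)-4,5-dihydrofuran-3-yl]methanol | OCC1=C(c2cc(OC)c(OC)c(OC)c2)OC[C@@H]1Cc1ccc(OC)c(OC)c1
F3 | step 2 | (R)-4-benzyl-3-[(S)-3-(benzyloxy)-2-(3,4-dimethoxybenzyl)propanoyl]oxazolidin-2-one | C(OC[C@H](Cc1ccc(OC)c(OC)c1)C(=O)N1[C@H](Cc2ccccc2)COC1=O)c1ccccc1
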